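**Retrosynthetic overview**
1. Last bond and last ring: C9–C10 of the ten-membered carbocycle, closed by an intramolecular carbene-catalysed acyloin (crossed benzoin) addition. The C9 aldehyde, as its Breslow intermediate (an acyl anion), attacks the C10 methyl ketone and gives the tertiary α-hydroxy ketone directly, with no protecting groups.
2. The seco keto-aldehyde comes from selective ozonolysis of the citronellal-derived trisubstituted alkene (masked C9 aldehyde).
3. C3a–C4 and the α-methylene lactone: indium Barbier coupling of a 3-(bromomethyl)butenolide (C10–C11a, angelate and ketone in place) with an α-isobutyryloxy aldehyde (C4–C9).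
4. Western butenolide (first ring): Brown alkoxyallylboration of a silylpropynal (C11, C11a), angeloylation, acrylate ester, ring-closing metathesis, alkyne hydration (C10 ketone).
5. Eastern aldehyde: (R)-citronellal (C6), proline α-aminoxylation (C5), orthoester mono-acylation, oxidation. Ring order: five-membered lactone first, ten-membered carbocycle last.

Assumption: the SMILES is read as the (3aR,4R,5R,6R,10R,11R,11aS)-cyclodeca[b]furan-2,9-dione with a (Z)-2-methylbut-2-enoate (angelate) on C11; these locants (O1, C2 lactone C=O, C3 =CH2, C3a, C4 OH, C5 O-isobutyryl, C6 CH3, C9 C=O, C10 C(OH)CH3, C11, C11a) are used below.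

**Route**

Step 1
Reactants: 1 3-(methoxymethoxy)prop-1-ene; 2 3-(trimethylsilyl)prop-2-ynal
Product: 7 (3S,4S)-4-(methoxymethoxy)-1-(trimethylsilyl)hex-5-en-1-yn-3-ol, via allyllithium 3 (not isolated), via lithium borate 4 (not isolated), via allylborane 5 (not isolated), via borinate 6 (not isolated)
Conditions: s-BuLi, THF, −78 °C; (+)-Ipc2BOMe [(+)-B-methoxydiisopinocampheylborane, from (−)-α-pinene]; BF3·OEt2; then 2, −78 °C; HOCH2CH2NH2, Et2O, 23 °C
Reagents that add atoms: none
Why: Brown (Z)-γ-alkoxyallylboration through a chair transition state gives the syn monoprotected diol, and the isopinocampheyl groups from (−)-α-pinene direct attack to the Re face of the ynal, setting the future C11 and C11a as (3S,4S).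

Step 2
Reactants: 7 (3S,4S)-4-(methoxymethoxy)-1-(trimethylsilyl)hex-5-en-1-yn-3-ol; 8 angelic acid [(2Z)-2-methylbut-2-enoic acid]
Product: 10 (3S,4S)-3-(methoxymethoxy)-6-(trimethylsilyl)hex-1-en-5-yn-4-yl (2Z)-2-methylbut-2-enoate, via mixed anhydride 9 (not isolated)
Conditions: 2,4,6-Cl3C6H2COCl, Et3N, toluene, 23 °C; then 7, 80 °C
Reagents that add atoms: none
Why: Yamaguchi-type mixed-anhydride acylation without a nucleophilic pyridine catalyst esterifies the propargylic alcohol and keeps the Z geometry of the angeloyl group; no stereocentre is touched.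

Step 3
Reactants: 10 (3S,4S)-3-(methoxymethoxy)-6-(trimethylsilyl)hex-1-en-5-yn-4-yl (2Z)-2-methylbut-2-enoate
Product: 11 (3S,4S)-3-hydroxy-6-(trimethylsilyl)hex-1-en-5-yn-4-yl (2Z)-2-methylbut-2-enoate
Conditions: ZnBr2 (1 equiv), n-PrSH (2 equiv), CH2Cl2, 0 °C, 10 min; used at once
Reagents that add atoms: none
Why: Lewis-acid/thiol acetal exchange cleaves the methoxymethyl ether within minutes, too fast for angelate migration, and leaves the alkynylsilane and both stereocentres untouched.

Step 4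
Reactants: 11 (3S,4S)-3-hydroxy-6-(trimethylsilyl)hex-1-en-5-yn-4-yl (2Z)-2-methylbut-2-enoate; 12 2-(bromomethyl)prop-2-enoic acid
Product: 14 (3S,4S)-4-{[(2Z)-2-methylbut-2-enoyl]oxy}-6-(trimethylsilyl)hex-1-en-5-yn-3-yl 2-(bromomethyl)prop-2-enoate, via O-acylisourea 13 (not isolated)
Conditions: N,N'-dicyclohexylcarbodiimide, 4-(dimethylamino)pyridine (5 mol%), CH2Cl2, 0 °C
Reagents that add atoms: none
Why: Steglich esterification of the allylic alcohol at 0 °C outruns acyl migration and bromide displacement; no stereocentre is changed.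

Step 5
Reactants: 14 (3S,4S)-4-{[(2Z)-2-methylbut-2-enoyl]oxy}-6-(trimethylsilyl)hex-1-en-5-yn-3-yl 2-(bromomethyl)prop-2-enoate
Product: 15 (1S)-1-[(2S)-4-(bromomethyl)-5-oxo-2,5-dihydrofuran-2-yl]-3-(trimethylsilyl)prop-2-yn-1-yl (2Z)-2-methylbut-2-enoate
Conditions: second-generation Hoveyda–Grubbs catalyst [RuCl2(H2IMes)(=CH-C6H4-2-OiPr)] (5 mol%), toluene (5 mM), 80 °C
Reagents that add atoms: none
Why: Ring-closing metathesis between the only monosubstituted alkene and the 2-substituted acrylate closes the butenolide, the silyl-capped alkyne and the trisubstituted angelate being inert; C11a keeps its configuration.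

Step 6
Reactants: 15 (1S)-1-[(2S)-4-(bromomethyl)-5-oxo-2,5-dihydrofuran-2-yl]-3-(trimethylsilyl)prop-2-yn-1-yl (2Z)-2-methylbut-2-enoate
Product: 17 (1R)-1-[(2S)-4-(bromomethyl)-5-oxo-2,5-dihydrofuran-2-yl]-2-oxopropyl (2Z)-2-methylbut-2-enoate, via terminal alkyne 16 (not isolated)
Conditions: Ph3PAuNTf2 (monovalent gold, 5 mol%), H2O (5 equiv), 1,4-dioxane, 23 °C
Reagents that add atoms: water (O)
Why: Gold-catalysed Markovnikov hydration of the propargylic ester, assisted by 5-exo attack of the angelate carbonyl and following protodesilylation, gives the methyl ketone with the ester returned to the same oxygen and C11 retained (the descriptor changes to R only through priorities).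

Step 7
Reactants: 18 (R)-citronellal [(3R)-3,7-dimethyloct-6-enal]
Product: 20 (2R,3R)-3,7-dimethyl-2-[(phenylamino)oxy]oct-6-en-1-ol, via aminoxy aldehyde 19 (not isolated)
Conditions: PhNO, L-proline (20 mol%), CHCl3, 4 °C; then NaBH4, EtOH, 0 °C
Reagents that add atoms: nitrosobenzene (O=Nc1ccccc1)
Why: Proline-catalysed enamine α-aminoxylation (O-selective nitroso aldol) with L-proline sets the future C5 as 2R under catalyst control over the existing methyl centre, and immediate borohydride reduction prevents epimerisation.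

Step 8
Reactants: 20 (2R,3R)-3,7-dimethyl-2-[(phenylamino)oxy]oct-6-en-1-ol
Product: 21 (2R,3R)-3,7-dimethyloct-6-ene-1,2-diol
Conditions: Zn dust, AcOH/EtOH (1:3), 23 °C
Reagents that add atoms: none
Why: Dissolving-metal reduction cleaves the weak N–O bond without touching the trisubstituted alkene or either stereocentre.

Step 9
Reactants: 21 (2R,3R)-3,7-dimethyloct-6-ene-1,2-diol
Product: 23 (2R,3R)-1-hydroxy-3,7-dimethyloct-6-en-2-yl 2-methylpropanoate, via cyclic orthoester 22 (not isolated)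
Conditions: iPrC(OMe)3, pyridinium p-toluenesulfonate (2 mol%), CH2Cl2, 23 °C; then H2O, 23 °C; used at once
Reagents that add atoms: trimethyl orthoisobutyrate (COC(OC)(OC)C(C)C); water (O)
Why: Transorthoesterification gives the five-membered cyclic orthoester, whose mild acid hydrolysis opens kinetically to the ester of the more hindered secondary hydroxyl, so the isobutyrate lands on the C5 oxygen with retention.

Step 10
Reactants: 23 (2R,3R)-1-hydroxy-3,7-dimethyloct-6-en-2-yl 2-methylpropanoate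
Product: 24 (2R,3R)-3,7-dimethyl-1-oxooct-6-en-2-yl 2-methylpropanoate
Conditions: Dess–Martin periodinane, CH2Cl2, 0 to 23 °C; used crude
Reagents that add atoms: none
Why: Dess–Martin oxidation of the primary alcohol under near-neutral conditions gives the α-acyloxy aldehyde before the ester can migrate and without epimerising the α-centre.

Step 11
Reactants: 17 (1R)-1-[(2S)-4-(bromomethyl)-5-oxo-2,5-dihydrofuran-2-yl]-2-oxopropyl (2Z)-2-methylbut-2-enoate; 24 (2R,3R)-3,7-dimethyl-1-oxooct-6-en-2-yl 2-methylpropanoate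
Product: 26 (1R)-1-[(2S,3R)-3-{(1R,2R,3R)-1-hydroxy-3,7-dimethyl-2-[(2-methylpropanoyl)oxy]oct-6-en-1-yl}-4-methylidene-5-oxooxolan-2-yl]-2-oxopropyl (2Z)-2-methylbut-2-enoate, via allylindium 25 (not isolated)
Conditions: In powder (1.5 equiv), THF/H2O (1:1), 23 °C
Reagents that add atoms: none
Why: Indium Barbier allylation in which the allylindium from the 3-(bromomethyl)butenolide reacts through its ring carbon (SE2′) in a six-membered chair: attack anti to the C11a side chain sets C3a (trans lactone), the equatorial aldehyde substituent sets C4, the α-methylene lactone is unveiled with the new C4 hydroxyl left free, and the aldehyde reacts in preference to the ketone.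

Step 12
Reactants: 26 (1R)-1-[(2S,3R)-3-{(1R,2R,3R)-1-hydroxy-3,7-dimethyl-2-[(2-methylpropanoyl)oxy]oct-6-en-1-yl}-4-methylidene-5-oxooxolan-2-yl]-2-oxopropyl (2Z)-2-methylbut-2-enoate
Product: 28 (1R)-1-[(2S,3R)-3-{(1R,2R,3R)-1-hydroxy-3-methyl-2-[(2-methylpropanoyl)oxy]-6-oxohexyl}-4-methylidene-5-oxooxolan-2-yl]-2-oxopropyl (2Z)-2-methylbut-2-enoate, via ozonide 27 (not isolated)
Conditions: O3, CH2Cl2, Sudan Red 7B (trace), −78 °C; then PPh3, −78 to 23 °C
Reagents that add atoms: ozone ([O-][O+]=O)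
Why: Ozonolysis with reductive work-up, stopped at the indicator end-point, cleaves only the electron-rich trisubstituted alkene, the conjugated exocyclic methylene and the angelate reacting one to two orders of magnitude more slowly.

Step 13
Reactants: 28 (1R)-1-[(2S,3R)-3-{(1R,2R,3R)-1-hydroxy-3-methyl-2-[(2-methylpropanoyl)oxy]-6-oxohexyl}-4-methylidene-5-oxooxolan-2-yl]-2-oxopropyl (2Z)-2-methylbut-2-enoate
Product: 30 (3aR,4R,5R,6R,10R,11R,11aS)-4,10-dihydroxy-6,10-dimethyl-3-methylidene-5-[(2-methylpropanoyl)oxy]-2,9-dioxododecahydrocyclodeca[b]furan-11-yl (2Z)-2-methylbut-2-enoate, via Breslow intermediate 29 (not isolated)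
Conditions: 2-(pentafluorophenyl)-6,7-dihydro-5H-pyrrolo[2,1-c][1,2,4]triazol-2-ium tetrafluoroborate (20 mol%), iPr2NEt (20 mol%), CH2Cl2 (2 mM, slow addition of 28), 23 °C
Reagents that add atoms: none
Why: Proposed new method: the triazolylidene adds to the unhindered aldehyde to give Breslow intermediate 29 (acyl anion at C9), whose enaminol carbon attacks the inductively activated α-acyloxy methyl ketone across the chain, and proton transfer with loss of the carbene releases the ten-membered α-hydroxy ketone; high dilution and a weakly nucleophilic N-pentafluorophenyl carbene disfavour Stetter-type capture by the methylene lactone, the amine base is too weak for acyl shift or epimerisation, and polar Felkin–Anh attack anti to the C11 acyloxy group is expected to set C10 as R; the closest known reactions are the intramolecular crossed aldehyde–ketone benzoin (five- and six-membered rings) and carbene-catalysed acyl-anion macrocyclisation of the Stetter type.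

**Compound list**
1 | 3-(methoxymethoxy)prop-1-ene | C=CCOCOC | starting material
2 | 3-(trimethylsilyl)prop-2-ynal | O=CC#C[Si](C)(C)C | starting material
3 | [(Z)-3-(methoxymethoxy)prop-2-en-1-yl]lithium | [Li]C/C=C\OCOC | intermediate
4 | lithium methoxy[(Z)-3-(methoxymethoxy)allyl]bis(isopinocampheyl)borate | [Li+].CO[B-](C/C=C\OCOC)([C@H]1C[C@H]2C[C@@H]([C@@H]1C)C2(C)C)[C@H]1C[C@H]2C[C@@H]([C@@H]1C)C2(C)C | intermediate
5 | [(Z)-3-(methoxymethoxy)allyl]bis(isopinocampheyl)borane | COCO/C=C\CB([C@H]1C[C@H]2C[C@@H]([C@@H]1C)C2(C)C)[C@H]1C[C@H]2C[C@@H]([C@@H]1C)C2(C)C | intermediate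
6 | bis(isopinocampheyl)borinate ester of 7 | C=C[C@H](OCOC)[C@@H](OB([C@H]1C[C@H]2C[C@@H]([C@@H]1C)C2(C)C)[C@H]1C[C@H]2C[C@@H]([C@@H]1C)C2(C)C)C#C[Si](C)(C)C | intermediate
7 | (3S,4S)-4-(methoxymethoxy)-1-(trimethylsilyl)hex-5-en-1-yn-3-ol | C=C[C@H](OCOC)[C@@H](O)C#C[Si](C)(C)C | intermediate
8 | angelic acid, (2Z)-2-methylbut-2-enoic acid | C/C=C(/C)C(=O)O | starting material
9 | angelic 2,4,6-trichlorobenzoic anhydride | C/C=C(/C)C(=O)OC(=O)c1c(Cl)cc(Cl)cc1Cl | intermediate
10 | (3S,4S)-3-(methoxymethoxy)-6-(trimethylsilyl)hex-1-en-5-yn-4-yl (2Z)-2-methylbut-2-enoate | C=C[C@H](OCOC)[C@@H](OC(=O)/C(C)=C\C)C#C[Si](C)(C)C | intermediate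
11 | (3S,4S)-3-hydroxy-6-(trimethylsilyl)hex-1-en-5-yn-4-yl (2Z)-2-methylbut-2-enoate | C=C[C@H](O)[C@@H](OC(=O)/C(C)=C\C)C#C[Si](C)(C)C | intermediate
12 | 2-(bromomethyl)prop-2-enoic acid | C=C(CBr)C(=O)O | starting material
13 | O-[2-(bromomethyl)acryloyl]-N,N'-dicyclohexylisourea | C=C(CBr)C(=O)OC(=NC1CCCCC1)NC1CCCCC1 | intermediate
14 | (3S,4S)-4-{[(2Z)-2-methylbut-2-enoyl]oxy}-6-(trimethylsilyl)hex-1-en-5-yn-3-yl 2-(bromomethyl)prop-2-enoate | C=C[C@H](OC(=O)C(=C)CBr)[C@@H](OC(=O)/C(C)=C\C)C#C[Si](C)(C)C | intermediate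
15 | (1S)-1-[(2S)-4-(bromomethyl)-5-oxo-2,5-dihydrofuran-2-yl]-3-(trimethylsilyl)prop-2-yn-1-yl (2Z)-2-methylbut-2-enoate | BrCC1=C[C@H](OC1=O)[C@@H](OC(=O)/C(C)=C\C)C#C[Si](C)(C)C | intermediate
16 | (1S)-1-[(2S)-4-(bromomethyl)-5-oxo-2,5-dihydrofuran-2-yl]prop-2-yn-1-yl (2Z)-2-methylbut-2-enoate | BrCC1=C[C@H](OC1=O)[C@@H](OC(=O)/C(C)=C\C)C#C | intermediate
17 | (1R)-1-[(2S)-4-(bromomethyl)-5-oxo-2,5-dihydrofuran-2-yl]-2-oxopropyl (2Z)-2-methylbut-2-enoate | BrCC1=C[C@H](OC1=O)[C@@H](OC(=O)/C(C)=C\C)C(C)=O | intermediate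
18 | (R)-citronellal, (3R)-3,7-dimethyloct-6-enal | O=CC[C@H](C)CCC=C(C)C | starting material
19 | (2R,3R)-3,7-dimethyl-2-[(phenylamino)oxy]oct-6-enal | O=C[C@H](ONc1ccccc1)[C@H](C)CCC=C(C)C | intermediate
20 | (2R,3R)-3,7-dimethyl-2-[(phenylamino)oxy]oct-6-en-1-ol | OC[C@H](ONc1ccccc1)[C@H](C)CCC=C(C)C | intermediate
21 | (2R,3R)-3,7-dimethyloct-6-ene-1,2-diol | OC[C@H](O)[C@H](C)CCC=C(C)C | intermediate
22 | (4R)-2-methoxy-4-[(2R)-6-methylhept-5-en-2-yl]-2-(propan-2-yl)-1,3-dioxolane (both C2 epimers) | COC1(C(C)C)OC[C@H](O1)[C@H](C)CCC=C(C)C | intermediate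
23 | (2R,3R)-1-hydroxy-3,7-dimethyloct-6-en-2-yl 2-methylpropanoate | OC[C@H](OC(=O)C(C)C)[C@H](C)CCC=C(C)C | intermediate
24 | (2R,3R)-3,7-dimethyl-1-oxooct-6-en-2-yl 2-methylpropanoate | O=C[C@H](OC(=O)C(C)C)[C@H](C)CCC=C(C)C | intermediate
25 | allylindium reagent from 17, drawn as the dibromide: {[(5S)-5-{(1R)-1-[(2Z)-2-methylbut-2-enoyloxy]-2-oxopropyl}-2-oxo-2,5-dihydrofuran-3-yl]methyl}indium dibromide | Br[In](Br)CC1=C[C@H](OC1=O)[C@@H](OC(=O)/C(C)=C\C)C(C)=O | intermediate
26 | (1R)-1-[(2S,3R)-3-{(1R,2R,3R)-1-hydroxy-3,7-dimethyl-2-[(2-methylpropanoyl)oxy]oct-6-en-1-yl}-4-methylidene-5-oxooxolan-2-yl]-2-oxopropyl (2Z)-2-methylbut-2-enoate | C=C1C(=O)O[C@H]([C@@H](OC(=O)/C(C)=C\C)C(C)=O)[C@H]1[C@@H](O)[C@H](OC(=O)C(C)C)[C@H](C)CCC=C(C)C | intermediate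
27 | secondary ozonide (3,3-dimethyl-1,2,4-trioxolane) of the trisubstituted alkene of 26 | C=C1C(=O)O[C@H]([C@@H](OC(=O)/C(C)=C\C)C(C)=O)[C@H]1[C@@H](O)[C@H](OC(=O)C(C)C)[C@H](C)CCC2OOC(C)(C)O2 | intermediate
28 | (1R)-1-[(2S,3R)-3-{(1R,2R,3R)-1-hydroxy-3-methyl-2-[(2-methylpropanoyl)oxy]-6-oxohexyl}-4-methylidene-5-oxooxolan-2-yl]-2-oxopropyl (2Z)-2-methylbut-2-enoate | C=C1C(=O)O[C@H]([C@@H](OC(=O)/C(C)=C\C)C(C)=O)[C@H]1[C@@H](O)[C@H](OC(=O)C(C)C)[C@H](C)CCC=O | intermediate
29 | Breslow intermediate: enaminol formed from the aldehyde of 28 and the triazolylidene | C=C1C(=O)O[C@H]([C@@H](OC(=O)/C(C)=C\C)C(C)=O)[C@H]1[C@@H](O)[C@H](OC(=O)C(C)C)[C@H](C)CCC(O)=C3N(c4c(F)c(F)c(F)c(F)c4F)N=C5CCCN35 | intermediate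
30 | (3aR,4R,5R,6R,10R,11R,11aS)-4,10-dihydroxy-6,10-dimethyl-3-methylidene-5-[(2-methylpropanoyl)oxy]-2,9-dioxododecahydrocyclodeca[b]furan-11-yl (2Z)-2-methylbut-2-enoate (CNP0223049.1) | C=C1C(=O)O[C@H]2[C@H]1[C@@H](O)[C@H](OC(=O)C(C)C)[C@H](C)CCC(=O)[C@](C)(O)[C@@H]2OC(=O)/C(C)=C\C | target

**Step count**
Total: 13 steps. Longest linear sequence: 9 steps (steps 1–6, then 11–13); the eastern branch is steps 7–10.

**Three steps most likely to fail**

Step 13 (carbene-catalysed ten-membered acyloin closure). The risks are ring strain with a reversible addition, Stetter-type capture of the Breslow intermediate by the α-methylene lactone, and oligomers. Fallback: mask the Michael acceptor and cyclise the masked compound. Setting out from 28, conjugate addition of thiophenol (PhSH, Et3N 5 mol%, CH2Cl2, 0 °C) gives the phenylthio-masked keto-aldehyde F1. The same triazolium/iPr2NEt cyclisation at 2 mM then gives the macrocyclic sulfide F2. NaIO4 (MeOH/H2O, 0 °C) gives the sulfoxide F3, and warming in toluene (80 °C) expels benzenesulfenic acid and restores the exocyclic methylene, coming back to the route at 30.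

Step 11 (Barbier coupling). The chair and the butenolide face fix C3a and C4, but the required C4 configuration is anti-Felkin with respect to the C5 acyloxy group, so the C4 epimer may form in quantity. Fallback: set C4 by hydride instead of by allylation. Setting out from 15 and 24, the same indium coupling with the silylalkyne 15 (no second ketone present) gives the alkyne adduct as its C4 epimer F4 together with the wanted alkyne carbinol F6. Dess–Martin oxidation of the mixture gives the C4 ketone F5. NaBH4/CeCl3·7H2O (MeOH, −78 °C) reduces it under polar Felkin–Anh control, anti to the C5 acyloxy group, which now gives the required 4,5-syn alcohol, the alkyne carbinol F6. Gold-catalysed hydration as in step 6 then comes back to the route at 26.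

Step 12 (selective ozonolysis). Over-oxidation of the angelate or the methylene lactone on a late, valuable intermediate is possible. Fallback: setting out from 26, mCPBA (1.05 equiv, CH2Cl2, 0 °C) epoxidises only the electron-rich trisubstituted alkene to give the epoxide F7. H5IO6 (THF/H2O, 0 °C) cleaves the epoxide to the aldehyde, coming back to the route at 28.

**Further compounds**
F1 | step 13 | phenylthio adduct of 28: 4-[(phenylsulfanyl)methyl]-5-oxooxolane in place of the 4-methylidene lactone (both C4 epimers), other centres as in 28 | C(Sc2ccccc2)C1C(=O)O[C@H]([C@@H](OC(=O)/C(C)=C\C)C(C)=O)[C@H]1[C@@H](O)[C@H](OC(=O)C(C)C)[C@H](C)CCC=O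
F2 | step 13 | macrocyclic sulfide: 3-[(phenylsulfanyl)methyl] analogue of 30 (both C3 epimers) | C(Sc3ccccc3)C1C(=O)O[C@H]2[C@H]1[C@@H](O)[C@H](OC(=O)C(C)C)[C@H](C)CCC(=O)[C@](C)(O)[C@@H]2OC(=O)/C(C)=C\C
F3 | step 13 | macrocyclic sulfoxide: 3-[(phenylsulfinyl)methyl] analogue of 30 | C(S(=O)c3ccccc3)C1C(=O)O[C@H]2[C@H]1[C@@H](O)[C@H](OC(=O)C(C)C)[C@H](C)CCC(=O)[C@](C)(O)[C@@H]2OC(=O)/C(C)=C\C
F4 | step 11 | C4-epimeric Barbier adduct of 15 and 24 (silylalkyne in place of the ketone, carbinol centre 1S) | C=C1C(=O)O[C@H]([C@@H](OC(=O)/C(C)=C\C)C#C[Si](C)(C)C)[C@H]1[C@H](O)[C@H](OC(=O)C(C)C)[C@H](C)CCC=C(C)C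
F5 | step 11 | C4 ketone from oxidation of F4 and F6 | C=C1C(=O)O[C@H]([C@@H](OC(=O)/C(C)=C\C)C#C[Si](C)(C)C)[C@H]1C(=O)[C@H](OC(=O)C(C)C)[C@H](C)CCC=C(C)C
F6 | step 11 | silylalkyne analogue of 26 with the correct (1R) carbinol | C=C1C(=O)O[C@H]([C@@H](OC(=O)/C(C)=C\C)C#C[Si](C)(C)C)[C@H]1[C@@H](O)[C@H](OC(=O)C(C)C)[C@H](C)CCC=C(C)C
F7 | step 12 | epoxide of the trisubstituted alkene of 26 (both epoxide epimers) | C=C1C(=O)O[C@H]([C@@H](OC(=O)/C(C)=C\C)C(C)=O)[C@H]1[C@@H](O)[C@H](OC(=O)C(C)C)[C@H](C)CCC2OC2(C)C
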